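**Retrosynthetic overview**

1. Both target rings are opened in one stroke to an acyclic α'-hydroxy tetraketo ester: ring B (furanone) at O1–C2 (retro cyclodehydration of an α'-hydroxy-1,3-diketone) and ring A (cyclopentenone) at C5–C6 (retro 4π closure/aldol of C5 onto an α-keto ester).
2. The (Z)-2,3-dimethoxy-ene-1,4-dione keto ester is unmasked in the same flask from a 3,4-dimethoxyfuran-2-carboxylate by singlet-oxygen oxidation; this sacrificial furan supplies C6–C9 and the ester carbon.
3. The furyl hydroxy diketone comes from a crossed Claisen condensation of 4'-hydroxyacetophenone with a furyl glycolate, itself made from a furylmagnesium reagent and ethyl glyoxylate.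
4. The furan comes from a Hinsberg condensation of dimethyl diglycolate with dimethyl oxalate, then O-methylation, mono-saponification and protodecarboxylation.
5. Forward ring order: sacrificial furan (steps 1–4), then in one operation the furan is opened and rings B and A are formed together with both stereocentres (step 7).

Assumption: atom numbers in the text are those of the target (O1, C2 aryl, C3, C4 ketone, C5 spiro, C6 carbinol, C7, C8, C9 ketone); the sense of induction of the chiral acid in step 7 must be found by experiment, so the route is written for whichever enantiomer delivers (5S,6R)-17.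

**Route**

Step 1
Reactants: 1 dimethyl diglycolate; 2 dimethyl oxalate
Product: 3 dimethyl 3,4-dihydroxyfuran-2,5-dicarboxylate
Conditions: NaOMe (2.2 equiv), MeOH, reflux; then aq. HCl
Reagents that add atoms: none
Why: Hinsberg furan synthesis, a double Claisen condensation of both activated methylenes of 1 onto the two ester carbonyls of 2, driven by formation of the aromatic disodium bis-enolate; no stereocentre.

Step 2
Reactants: 3 dimethyl 3,4-dihydroxyfuran-2,5-dicarboxylate
Product: 4 dimethyl 3,4-dimethoxyfuran-2,5-dicarboxylate
Conditions: MeI (2.5 equiv), K2CO3, DMF, 40 °C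
Reagents that add atoms: iodomethane, CI
Why: Williamson O-methylation of the two acidic enolic hydroxyls (vinylogous acids); no stereocentre.

Step 3
Reactants: 4 dimethyl 3,4-dimethoxyfuran-2,5-dicarboxylate
Product: 5 3,4-dimethoxy-5-(methoxycarbonyl)furan-2-carboxylic acid
Conditions: KOH (1.0 equiv), MeOH/THF, 0 → 20 °C; then aq. HCl
Reagents that add atoms: potassium hydroxide, [K+].[OH-]
Why: mono-saponification of a symmetrical diester, in which the first carboxylate deactivates the remaining conjugated ester and unreacted 4 is recycled; no stereocentre.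

Step 4
Reactants: 5 3,4-dimethoxy-5-(methoxycarbonyl)furan-2-carboxylic acid
Product: 6 methyl 3,4-dimethoxyfuran-2-carboxylate
Conditions: Ag2CO3 (10 mol%), AcOH (5 mol%), DMSO, 120 °C
Reagents that add atoms: none
Why: Ag2CO3-catalysed protodecarboxylation of a heteroaryl 2-carboxylic acid bearing an ortho alkoxy group, which leaves the methyl ester untouched; no stereocentre.

Step 5
Reactants: 6 methyl 3,4-dimethoxyfuran-2-carboxylate; 7 ethyl glyoxylate
Product: 9 methyl 5-(2-ethoxy-1-hydroxy-2-oxoethyl)-3,4-dimethoxyfuran-2-carboxylate (racemic), via furylmagnesium chloride 8 (not isolated)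
Conditions: (2,2,6,6-tetramethylpiperidin-1-yl)MgCl·LiCl (1.1 equiv), THF, −40 °C; then 7 (freshly distilled), −78 → −20 °C; then 1 M HCl
Reagents that add atoms: none
Why: deprotonative magnesiation by the hindered magnesium amide at the only ring C–H (α to the ring oxygen, ortho to OMe, ester tolerated at low temperature) followed by Grignard 1,2-addition to the aldehyde of 7; the new carbinol centre is racemic and is erased in step 7.

Step 6
Reactants: 9 methyl 5-(2-ethoxy-1-hydroxy-2-oxoethyl)-3,4-dimethoxyfuran-2-carboxylate; 10 4'-hydroxyacetophenone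
Product: 12 methyl 5-[1-hydroxy-4-(4-hydroxyphenyl)-2,4-dioxobutyl]-3,4-dimethoxyfuran-2-carboxylate (racemic; diketone largely enolised), via dilithium enolate 11 (not isolated)
Conditions: 10 (2.5 equiv), LiN(SiMe3)2 (6.2 equiv), THF, −78 °C; then 9, −78 → 0 °C; then AcOH
Reagents that add atoms: none
Why: crossed Claisen condensation in which the phenolate–enolate dianion is acylated at carbon by the aliphatic α-oxido ethyl ester (the classical entry to α'-hydroxy-1,3-diketones) while the hindered, conjugated furoate ester is spared and the product is protected as its enolate; the carbinol centre stays racemic.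

Step 7
Reactants: 12 methyl 5-[1-hydroxy-4-(4-hydroxyphenyl)-2,4-dioxobutyl]-3,4-dimethoxyfuran-2-carboxylate
Product: 17 target, via furan endoperoxide 13 (not isolated), via open-chain enedione 14 (not isolated), via pyranone hemiketal 15 (not isolated), via acyl hydroxyfuran 16 (not isolated)
Conditions: O2, hν (visible), tetraphenylporphyrin (0.5 mol%), CH2Cl2, −78 °C; Ar purge, Me2S (1.5 equiv), −78 → 0 °C, dark; volatiles (Me2S, DMSO) removed at 0.1 mbar; then CHCl3, 5 Å MS, 3,3'-bis(2,4,6-triisopropylphenyl)-1,1'-binaphthyl-2,2'-diyl N-triflylphosphoramide (10 mol%, enantiomer chosen for the configuration of 17), −20 → 20 °C, dark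
Reagents that add atoms: dioxygen, O=O
Why: Proposed new method: [4+2] cycloaddition of singlet oxygen to the electron-rich 3,4-dimethoxyfuran (the hydrogen-bonded diketone enol and the acyl phenol react far more slowly) and Me2S reduction of endoperoxide 13 give the (Z)-ene-dione 14, which rests as the six-membered hemiketal 15 (a photo-oxygenative Achmatowicz reaction) until the chiral Brønsted acid draws it back through the ring-chain equilibrium; the α'-hydroxy-1,3-diketone then cyclodehydrates to the 3(2H)-furanone (ring B, the standard acid closure of such diketones, which also erases the racemic carbinol centre), and its enol form 16 closes ring A by the terminal event of a Piancatelli rearrangement, a Nazarov-type conrotatory 4π closure (equally a dearomatising intramolecular aldol) of the hydroxypentadienyl cation C5=C9(OH)–C8=C7–C6(OH+)CO2Me; O1 sits inside (small ring oxygen, with C4=O outside and hydrogen-bonded to the C9 enol) and the protonated C6 oxygen carrying the bulky phosphoramide anion sits outside with the ester inside, so conrotation places OH cis to O1 and CO2Me cis to C4 (the target relative configuration, the same sense as the Piancatelli outcome for 5-substituted furans), while the chiral counter-anion selects the direction of conrotation and hence (5S,6R); closest known chemistry is the chiral phosphoric acid catalysed aza-Piancatelli and Nazarov cyclisations and the singlet-oxygen furan to 4-hydroxycyclopentenone cascades.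

**Compound list**

1 | dimethyl diglycolate (dimethyl 2,2'-oxydiacetate) | COC(=O)COCC(=O)OC | starting material
2 | dimethyl oxalate | COC(=O)C(=O)OC | starting material
3 | dimethyl 3,4-dihydroxyfuran-2,5-dicarboxylate | COC(=O)c1oc(C(=O)OC)c(O)c1O | intermediate
4 | dimethyl 3,4-dimethoxyfuran-2,5-dicarboxylate | COC(=O)c1oc(C(=O)OC)c(OC)c1OC | intermediate
5 | 3,4-dimethoxy-5-(methoxycarbonyl)furan-2-carboxylic acid | COC(=O)c1oc(C(O)=O)c(OC)c1OC | intermediate
6 | methyl 3,4-dimethoxyfuran-2-carboxylate | COC(=O)c1occ(OC)c1OC | intermediate
7 | ethyl glyoxylate | CCOC(=O)C=O | starting material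
8 | [3,4-dimethoxy-5-(methoxycarbonyl)furan-2-yl]magnesium chloride (LiCl complex) | COC(=O)c1oc([Mg]Cl)c(OC)c1OC | intermediate (not isolated)
9 | methyl 5-(2-ethoxy-1-hydroxy-2-oxoethyl)-3,4-dimethoxyfuran-2-carboxylate (racemic) | CCOC(=O)C(O)c1oc(C(=O)OC)c(OC)c1OC | intermediate
10 | 4'-hydroxyacetophenone | CC(=O)c1ccc(O)cc1 | starting material
11 | dilithium 4-(1-oxidoethenyl)phenolate | [Li+].[Li+].C=C([O-])c1ccc([O-])cc1 | intermediate (not isolated)
12 | methyl 5-[1-hydroxy-4-(4-hydroxyphenyl)-2,4-dioxobutyl]-3,4-dimethoxyfuran-2-carboxylate (racemic) | COC(=O)c1oc(C(O)C(=O)CC(=O)c2ccc(O)cc2)c(OC)c1OC | intermediate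
13 | methyl 4-[1-hydroxy-4-(4-hydroxyphenyl)-2,4-dioxobutyl]-5,6-dimethoxy-2,3,7-trioxabicyclo[2.2.1]hept-5-ene-1-carboxylate (stereoisomer mixture) | COC(=O)C12OOC(O1)(C(O)C(=O)CC(=O)c3ccc(O)cc3)C(OC)=C2OC | intermediate (not isolated)
14 | methyl (3Z)-6-hydroxy-9-(4-hydroxyphenyl)-3,4-dimethoxy-2,5,7,9-tetraoxonon-3-enoate (racemic) | COC(=O)C(=O)/C(OC)=C(OC)\C(=O)C(O)C(=O)CC(=O)c1ccc(O)cc1 | intermediate (not isolated)
15 | methyl 2-hydroxy-6-[3-(4-hydroxyphenyl)-3-oxopropanoyl]-3,4-dimethoxy-5-oxo-5,6-dihydro-2H-pyran-2-carboxylate (diastereomer mixture) | COC(=O)C1(O)OC(C(=O)CC(=O)c2ccc(O)cc2)C(=O)C(OC)=C1OC | intermediate (not isolated)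
16 | methyl (3Z)-5-[3-hydroxy-5-(4-hydroxyphenyl)furan-2-yl]-3,4-dimethoxy-2,5-dioxopent-3-enoate | COC(=O)C(=O)/C(OC)=C(OC)\C(=O)c1oc(-c2ccc(O)cc2)cc1O | intermediate (not isolated)
17 | methyl (5S,6R)-6-hydroxy-2-(4-hydroxyphenyl)-7,8-dimethoxy-4,9-dioxo-1-oxaspiro[4.4]nona-2,7-diene-6-carboxylate | COC(=O)[C@@]1(O)C(OC)=C(OC)C(=O)[C@]12OC(c1ccc(O)cc1)=CC2=O | target

**Step count and risks**

Total steps: 7. Longest linear sequence: 7 steps (from compounds 1 and 2; compounds 7 and 10 are bought).

Steps most likely to fail:

1. Step 7 (one-flask furan opening and double ring closure). Singlet oxygen may also oxidise the diketone enol, and the endoperoxide may fragment before it is reduced. Traces of DMSO and the basic porphyrin can buffer the chiral acid. Oxygen nucleophiles can compete with C5: the 3-hydroxyl of 16 or the side-chain hydroxyl of 14 can displace the C8 methoxy group in a chromone-type addition–elimination. The relative configuration rests on an inside/outside model, since a hydrogen-bonded aldol transition state would give the C6 epimer. The enantioselectivity is unproven, and a racemic background closure is possible. The fallback separates the two ring closures, isolates the cyclisation substrate and changes the mode of activation. It sets out from 12, which is cyclodehydrated on its own (TsOH·H2O cat., toluene, 60 °C, sieves) to the racemic furanone methyl 5-[5-(4-hydroxyphenyl)-3-oxo-2,3-dihydrofuran-2-yl]-3,4-dimethoxyfuran-2-carboxylate F1. Photo-oxygenation of F1 (O2, hν, tetraphenylporphyrin, CH2Cl2, −78 °C) gives the endoperoxide methyl 4-[5-(4-hydroxyphenyl)-3-oxo-2,3-dihydrofuran-2-yl]-5,6-dimethoxy-2,3,7-trioxabicyclo[2.2.1]hept-5-ene-1-carboxylate F2. Reduction with Me2S, an aqueous wash and filtration through silica then deliver 16 as an isolated compound with no free alcohol and no DMSO present. Ring A is closed as a metal-templated aldol with Cu(OTf)2 and the enantiomer of C2-symmetric 2,2'-(propane-2,2-diyl)bis(4-tert-butyl-4,5-dihydrooxazole) that gives the (5S,6R)-product (divalent copper, two-point binding of the α-keto ester), so the route is rejoined at 17.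

2. Step 6 (Claisen condensation on an unprotected α-hydroxy ester). The lithium alkoxide lowers the electrophilicity of the ester, the carbinol C–H can be removed to give an unreactive enediolate, the ketol can isomerise, and the furoate ester can be attacked instead. The fallback is a protect–acylate–deprotect sequence that sets out from 9. Silylation (TBSCl, imidazole, DMF) gives methyl 5-{1-[(tert-butyldimethylsilyl)oxy]-2-ethoxy-2-oxoethyl}-3,4-dimethoxyfuran-2-carboxylate F3. Acylation of dianion 11 with F3 under the step 6 conditions gives methyl 5-{1-[(tert-butyldimethylsilyl)oxy]-4-(4-hydroxyphenyl)-2,4-dioxobutyl}-3,4-dimethoxyfuran-2-carboxylate F4. Desilylation with HF·pyridine in THF returns to the route at 12.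

3. Step 5 (magnesiation and addition to ethyl glyoxylate). The metalated furoate can attack the ester of a second molecule, the magnesium amide can add to the ester, and ethyl glyoxylate is prone to polymerise and must be cracked just before use. The fallback reverses the polarity, using the furan as a nucleophile in electrophilic substitution instead of as a furyl anion. It sets out from 6, whose Friedel–Crafts acylation at the free C5 position with ethyl chlorooxoacetate (SnCl4, CH2Cl2, −20 → 0 °C) gives the keto ester methyl 5-(2-ethoxy-2-oxoacetyl)-3,4-dimethoxyfuran-2-carboxylate F5. Chemoselective reduction of the ketone of F5 (NaBH4, 0.3 equiv, EtOH/THF, −30 °C) comes back to the route at 9.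

**Further compounds**

F1 | step 7 | methyl 5-[5-(4-hydroxyphenyl)-3-oxo-2,3-dihydrofuran-2-yl]-3,4-dimethoxyfuran-2-carboxylate (racemic) | COC(=O)c1oc(C2OC(c3ccc(O)cc3)=CC2=O)c(OC)c1OC
F2 | step 7 | methyl 4-[5-(4-hydroxyphenyl)-3-oxo-2,3-dihydrofuran-2-yl]-5,6-dimethoxy-2,3,7-trioxabicyclo[2.2.1]hept-5-ene-1-carboxylate (stereoisomer mixture) | COC(=O)C12OOC(O1)(C3OC(c4ccc(O)cc4)=CC3=O)C(OC)=C2OC
F3 | step 6 | methyl 5-{1-[(tert-butyldimethylsilyl)oxy]-2-ethoxy-2-oxoethyl}-3,4-dimethoxyfuran-2-carboxylate (racemic) | CCOC(=O)C(O[Si](C)(C)C(C)(C)C)c1oc(C(=O)OC)c(OC)c1OC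
F4 | step 6 | methyl 5-{1-[(tert-butyldimethylsilyl)oxy]-4-(4-hydroxyphenyl)-2,4-dioxobutyl}-3,4-dimethoxyfuran-2-carboxylate (racemic) | COC(=O)c1oc(C(O[Si](C)(C)C(C)(C)C)C(=O)CC(=O)c2ccc(O)cc2)c(OC)c1OC
F5 | step 5 | methyl 5-(2-ethoxy-2-oxoacetyl)-3,4-dimethoxyfuran-2-carboxylate | CCOC(=O)C(=O)c1oc(C(=O)OC)c(OC)c1OC
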